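**Remark on the chemistry:** isochromene numbering is used throughout (C1 = OCH2, O2, C3 = acyl-bearing carbon, C4 = vinyl CH, C4a to C8a). The structure of precursor 10 was checked against the atom mapping of the cycloaddition and needs no correction: the propargyloxy oxygen and the furyl group are cis on C3=C4 (Z), and the furan methoxy group stands on furan C4. Acid 6 is taken to be purchasable.

## Structural features

Compound 13 is an achiral 1H-isochromene: benzene ring A (C4a to C8a) is fused to a six-membered oxygen ring made of C1H2, O2, C3 and C4, with a C3=C4 double bond. C3 carries a ketone whose other substituent is ring C, a 2,4-dimethoxyphenyl group, and ring A carries methoxy groups on the neighbouring carbons C6 and C7. There is no stereocentre, so none stand next to each other; the only stereochemical element of the route is the Z enol ether of the open-chain precursor 10, which becomes the ring-enforced cis arrangement at C3=C4. The fragile parts are the C3=C4 enol ether, which is also the alkene of an enone (acid hydrolysis, conjugate addition), the C1 methylene, which is benzylic and next to oxygen and so prone to autoxidation, and the electron-rich ring A. Ring C is trivial; the real difficulty is a 3-acyl-1H-isochromene with hydrogen at C4, made without the competing five-membered (phthalan) closure and with the oxygen pattern of ring A in place. The key step exploits the fact that the vicinal C6 and C7 oxygens are the image of a 3-oxygenated furan: the furan ring oxygen becomes the C7 oxygen, the furan methoxy group becomes the C6 methoxy group, furan C2 becomes C4a and furan C5 becomes C7. The chain C4=C3–O2–C1 is then a four-atom tether from furan C2 to a propargyl alkyne that supplies C8a and C8, so ring A and the pyran ring arise together.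

## Logic of the disconnections

13 to 12: the O–CH3 bond at C7 is cut. The C7 oxygen is the one ring A oxygen that cannot be carried through as a methyl ether, because it is the former furan ring oxygen. This makes 12, the direct outcome of the cycloaddition, the penultimate compound. The forward step must methylate a phenol without touching the enol ether enone or oxidising C1, which calls for a weak base and an inert atmosphere.

12 to 10 (through 11): the bonds C4a–C8a and C7–C8 are cut and the C4a–O bridge bond is restored. Both rings of the bicycle disappear at once, and what remains is a furan joined to an aryl ketone through an enol ether carrying a propargyl group. The forward step asks an electron-rich furan to add to an unactivated terminal alkyne through a four-atom tether, ahead of the [3,3] shift open to a propargyl vinyl ether, and asks 11 to open towards C7–O. The skeleton of 10 is kept unchanged. A silyl cap on its alkyne terminus and a reduced, protected form of its ketone were weighed as spectator changes and rejected: neither removes the [3,3] pathway, the first slows the cycloaddition, and both add steps.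

10 to 8 and 4 (through 9): the C3=C4 double bond is cut as an aldol condensation. This divides the precursor into two halves of similar size and uses the only enolisable position of 8. The forward step must give the Z isomer, which should be the thermodynamic one under reversible E1cB conditions, and must use a base that spares the terminal alkyne and does not trigger a sigmatropic shift of the enolate.

8 to 5 and 6 (through 7): the aryl–carbonyl bond is cut. Ring C is strongly activated at the position para to one methoxy group and ortho to the other, so the ketone can be made by acylation with the propargyl ether already present. This is the improvement in how the precursor is assembled: it avoids the union of an alkoxide with an α-halo ketone, which tends to divert through addition to the carbonyl group. The forward step needs an acylating species strong enough for 5 but free of metal Lewis acids that would attack the alkyne or the ethers.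

4 to 2 (through 3) and 2 to 1: the furan C4–OCH3 bond is cut back to C4–Br and the aldehyde is masked. A β-oxygenated furan is not accessible by electrophilic substitution, whereas the β-bromide 1 can be bought. The forward C–O coupling runs in hot methoxide, so the formyl group must be a base-stable acetal, and its removal must use acid weak enough to spare the methoxyfuran.

## Other disconnections considered

**Alternative 1:** The cut goes through C8a–C1 and C4a–C4. Ring A becomes 4,5-dimethoxybenzyne A3, released from the ortho-silylaryl triflate A4 by a fluoride source, and the C1–O2–C3–C4 unit becomes oxetan-3-one A2. In the forward direction the enolate of A2 would add to A3, the aryl anion would close onto the ketone, and the strained benzocyclobutenoxide would fragment to 6,7-dimethoxyisochroman-4-one A1, a formal insertion of the aryne into a C–C bond of the four-membered ketone.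
- In its favour: A3 is symmetric, so there is no regiochemical question; both ring A methoxy groups are present from the start; no sensitive furan is needed; C3 of A1 is acidic and can be acylated.
- Against it here: the enolate of A2 is strained and prone to self-condensation and ring opening, and simple ketone enolates tend to stop at α-arylation instead of inserting. A1 also carries a C4 carbonyl group that 13 lacks. After C-aroylation to the diketone A5, the C4 carbonyl would have to be reduced selectively in a largely enolised β-diketone whose two carbonyl groups are both deactivated aryl ketones, and the alcohol then dehydrated.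
- Comparison on structure: the alternative is better in that ring A arrives finished and no phenol methylation is needed. It is worse in that C4 has the wrong oxidation state and ring C is still to be attached, whereas the chosen plan sets the C3 acyl group and the C4 hydrogen before the rings close.
- Comparison on mechanism: it is ionic, runs at low temperature and has no competing sigmatropic pathway. The risk is of equal size but a different kind (the fate of the enolate and of the aryl anion).
- Comparison on step economy: it reaches the bicyclic core in its first step, which is better at that stage, but the corrections afterwards should bring it to the same count as the six steps of the chosen route, or more.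

**Alternative 2:** The cut goes through O2–C3 and C3–C4. The isochroman contracts to the phthalan acetal 1,5,6-trimethoxy-1,3-dihydroisobenzofuran A7, and C3 with its aroyl group becomes the diazoketone 2-diazo-1-(2,4-dimethoxyphenyl)ethan-1-one A8. In the forward direction a dirhodium tetracarboxylate catalyst would turn A8 into a metal carbene, the ring oxygen of A7 would capture it as an oxonium ylide, and a [1,2]-shift (Stevens rearrangement) of the acetal carbon would expand the five-membered ring to (2,4-dimethoxyphenyl)(4,6,7-trimethoxyisochroman-3-yl)methanone A6. β-Elimination of the C4 methoxy group of A6 (E1cB) would then give 13 and erase both stereocentres.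
- In its favour: it is the shortest plan, a union of two pieces of similar size followed by one elimination. Ring A is complete, the C3 acyl group and a C4 leaving group are created in the same event, and an acetal carbon is a good migrating group.
- Against it here: ylide formation is intermolecular and competes with carbene dimerisation, with capture by the exocyclic methoxy oxygen (whose ylide would give C–O insertion without ring expansion), with addition to the electron-rich arenes and with insertion into benzylic C–H bonds. The [1,2]-shift passes through a radical pair. A8 is a hazardous reagent.
- Comparison on structure: the alternative is the equal of the chosen plan in delivering exactly the enol ether enone, and better in that no methylation follows.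
- Comparison on mechanism: the choice among several nucleophilic sites by an unstabilised carbene is less predictable than the tether-controlled regiochemistry of the chosen cycloaddition.
- Comparison on step economy: the alternative is better, at about four steps, at the price of a diazo compound and an uncertain chemoselectivity.

**Alternative 3:** The cut goes through C1'–C2' and C5'–C6' of ring C (primed numbers for the benzoyl ring). Ring C is assembled from the ynone 1-(6,7-dimethoxy-1H-isochromen-3-yl)prop-2-yn-1-one A10 and the diene 1,3-dimethoxy-1-(trimethylsilyloxy)buta-1,3-diene A11. In the forward direction the methylene terminus of A11 would add to the alkyne terminus of A10 in a [4+2] cycloaddition, and loss of the methoxy and silyl groups from the adduct would aromatise it to the chelated phenol (2-hydroxy-4-methoxyphenyl)(6,7-dimethoxy-1H-isochromen-3-yl)methanone A9. O-Methylation of A9 would give 13.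
- In its favour: an activated ynone and an electron-rich diene should react under mild conditions with predictable regiochemistry. On this point the alternative is better than the chosen plan.
- Against it here: ring C is the one part of 13 that can be bought complete. Building it last leaves the isochromene unsolved, because A10 needs a separate synthesis of the bicyclic core with an acyl anchor at C3. A10 is also a delicate acceptor (a terminal ynone on an enol ether), and the hydrogen-bonded hydroxyl of A9 needs firmer methylation conditions.
- Comparison on structure: it addresses the easy ring and leaves the hard one.
- Comparison on mechanism: both plans make a benzene ring by cycloaddition and aromatisation and both end with an O-methylation, so they are equal in kind; the alternative's cycloaddition is the more certain.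
- Comparison on step economy: it is worse, since the steps to A10 are added to the two steps from A10 to 13.

Key step: step 5

## Route

Step 1
Reactants: 1 4-bromofuran-2-carbaldehyde
Product: 2 4-bromo-2-(dimethoxymethyl)furan
Conditions: HC(OMe)3, TsOH·H2O (cat.), MeOH, rt
Reagents that add atoms: trimethyl orthoformate, COC(OC)OC
Why: Acid-catalysed acetalisation of a non-enolisable aldehyde, driven by the orthoformate; the dimethyl acetal keeps the formyl group out of Cannizzaro and hemiacetal chemistry in the hot methoxide of step 2 and is removable with very weak acid.

Step 2
Reactants: 2 4-bromo-2-(dimethoxymethyl)furan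
Product: 4 4-methoxyfuran-2-carbaldehyde, via methoxy acetal 3 (not isolated)
Conditions: NaOMe, CuBr (cat.), MeOH–NMP, 100 °C; then aq. citric acid, THF, rt (pH about 3)
Reagents that add atoms: sodium methoxide, C[O-].[Na+]; water, O
Why: Ullmann-type C–O coupling of a heteroaryl bromide with methoxide under catalysis by monovalent copper, a known reaction of β-bromo five-membered heteroarenes such as 3-bromothiophene; the acetal is inert to the base. The weakly acidic work-up should hydrolyse only the furfural-type acetal, whose oxocarbenium ion is stabilised by the furan, and the freed formyl group then deactivates the methoxyfuran towards ring protonation.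

Step 3
Reactants: 5 1,3-dimethoxybenzene; 6 2-(prop-2-yn-1-yloxy)acetic acid
Product: 8 1-(2,4-dimethoxyphenyl)-2-(prop-2-yn-1-yloxy)ethan-1-one, via mixed anhydride 7 (not isolated)
Conditions: TFAA, H3PO4 (cat.), CH2Cl2, 0 °C to rt
Reagents that add atoms: none
Why: Friedel–Crafts acylation through the acyl trifluoroacetate 7, which is electrophilic enough for the doubly activated arene 5 without a metal Lewis acid, so the alkyne and the ethers are not endangered. Attack should occur at C4 of 5 (para to one methoxy group, ortho to the other; C2 is flanked on both sides), and the new ketone deactivates the ring against a second acylation.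

Step 4
Reactants: 8 1-(2,4-dimethoxyphenyl)-2-(prop-2-yn-1-yloxy)ethan-1-one; 4 4-methoxyfuran-2-carbaldehyde
Product: 10 (Z)-1-(2,4-dimethoxyphenyl)-3-(4-methoxyfuran-2-yl)-2-(prop-2-yn-1-yloxy)prop-2-en-1-one, via aldol adduct 9 (not isolated)
Conditions: KOH, EtOH–H2O, 0 °C to rt, dark
Reagents that add atoms: none
Why: Claisen–Schmidt aldol condensation in which 8 is the only enolisable partner and 4 cannot enolise; dehydration of 9 is a reversible E1cB process and should give the more stable Z isomer (furyl trans to the aroyl group, as in α-alkoxychalcones), which is the geometry the cycloaddition needs. Hydroxide is preferred to secondary amines because enamines of α-propargyloxy ketones are prone to [2,3]-sigmatropic shift.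

Step 5
Reactants: 10 (Z)-1-(2,4-dimethoxyphenyl)-3-(4-methoxyfuran-2-yl)-2-(prop-2-yn-1-yloxy)prop-2-en-1-one
Product: 12 (2,4-dimethoxyphenyl)(7-hydroxy-6-methoxy-1H-isochromen-3-yl)methanone, via oxanorbornadiene cycloadduct 11 (not isolated)
Conditions: 1,2-dichlorobenzene (degassed, dilute), BHT (cat.), 150 °C, sealed tube, dark
Reagents that add atoms: none
Why: On heating, the furan of 10 (diene; furan C2 becomes C4a, furan C5 becomes C7) and the tethered alkyne (C8a and C8) should combine in a concerted, probably asynchronous [4+2] cycloaddition to the oxanorbornadiene 11, with the C7–C8 bond to the unhindered alkyne terminus leading. The closest known reaction type is the intramolecular Diels–Alder reaction of furans with tethered alkynes followed by opening of the oxygen bridge to a phenol. The pyran ring closes through C4a–C8a as the tether ring of the cycloaddition (six-membered because the tether C4, C3, O2, C1 has four atoms; exo with respect to the alkyne), and ring A closes as the cycloaddition ring itself through C4a–C8a and C7–C8. In 11 the C4a–O bond should then ionise, because the resulting cation is a vinylogous oxocarbenium ion of the C6 methoxy group and is also conjugated with the enol ether oxygen O2, and loss of the C7 proton aromatises ring A, leaves the bridge oxygen as the C7 hydroxyl and makes the sequence irreversible. No stereocentre remains: the two bridgehead centres of 11 are fixed relative to each other by the bicycle and are erased on aromatisation. Regiochemistry needs no control beyond the tether, which allows only the C4a–C8a and C7–C8 pairing, and the Z alkene holds diene and dienophile on the same side. The direction of bridge opening is secured by the C6 methoxy group and by the fact that only C7 carries a hydrogen. What the substrate does not secure is chemoselectivity against the [3,3] shift of its propargyl vinyl ether unit, so the reaction is run dilute, dark, oxygen-free and at the lowest temperature that gives conversion.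

Step 6
Reactants: 12 (2,4-dimethoxyphenyl)(7-hydroxy-6-methoxy-1H-isochromen-3-yl)methanone
Product: 13 (2,4-dimethoxyphenyl)(6,7-dimethoxy-1H-isochromen-3-yl)methanone
Conditions: MeI, K2CO3, acetone, rt, Ar
Reagents that add atoms: iodomethane, CI
Why: Williamson O-methylation of a phenol (phenoxide from K2CO3, SN2 on MeI); the C7 hydroxyl is the only acidic site, all other oxygens are already ethers, and the weak base and inert atmosphere spare the enol ether enone and the C1 methylene.

## Compound list

1 | 4-bromofuran-2-carbaldehyde | O=Cc1cc(Br)co1 | starting material
2 | 4-bromo-2-(dimethoxymethyl)furan | COC(OC)c1cc(Br)co1 | intermediate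
3 | 2-(dimethoxymethyl)-4-methoxyfuran | COC(OC)c1cc(OC)co1 | intermediate
4 | 4-methoxyfuran-2-carbaldehyde | O=Cc1cc(OC)co1 | intermediate
5 | 1,3-dimethoxybenzene | COc1cccc(OC)c1 | starting material
6 | 2-(prop-2-yn-1-yloxy)acetic acid | C#CCOCC(=O)O | starting material
7 | 2-(prop-2-yn-1-yloxy)acetic trifluoroacetic anhydride | C#CCOCC(=O)OC(=O)C(F)(F)F | intermediate
8 | 1-(2,4-dimethoxyphenyl)-2-(prop-2-yn-1-yloxy)ethan-1-one | C#CCOCC(=O)c1ccc(OC)cc1OC | intermediate
9 | 1-(2,4-dimethoxyphenyl)-3-hydroxy-3-(4-methoxyfuran-2-yl)-2-(prop-2-yn-1-yloxy)propan-1-one (racemic, both diastereomers) | C#CCOC(C(O)c1cc(OC)co1)C(=O)c1ccc(OC)cc1OC | intermediate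
10 | (Z)-1-(2,4-dimethoxyphenyl)-3-(4-methoxyfuran-2-yl)-2-(prop-2-yn-1-yloxy)prop-2-en-1-one | C#CCO/C(=C\c1cc(OC)co1)C(=O)c1ccc(OC)cc1OC | intermediate
11 | (2,4-dimethoxyphenyl)(6-methoxy-4a,7-dihydro-1H-4a,7-epoxyisochromen-3-yl)methanone (racemic; bridgehead configuration fixed by the bicycle) | COc1ccc(C(=O)C2=CC34OC(C=C3CO2)C(OC)=C4)c(OC)c1 | intermediate
12 | (2,4-dimethoxyphenyl)(7-hydroxy-6-methoxy-1H-isochromen-3-yl)methanone | COc1ccc(C(=O)C2=Cc3cc(OC)c(O)cc3CO2)c(OC)c1 | intermediate
13 | (2,4-dimethoxyphenyl)(6,7-dimethoxy-1H-isochromen-3-yl)methanone | COc1ccc(C(=O)C2=Cc3cc(OC)c(OC)cc3CO2)c(OC)c1 | target

## Step count and least certain steps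

Total step count: 6. Longest linear sequence: 5 steps (steps 1, 2, 4, 5, 6); the branch through step 3 joins at step 4.

**Step 5 (key step).** The most likely failure is a [3,3]-sigmatropic shift of the propargyl vinyl ether unit, which an acyl group on the oxygen-bearing vinyl carbon is known to make easier and which could consume the substrate at the temperature the unactivated alkyne needs. Thermal Z to E isomerisation, polymerisation of the electron-rich furan and incomplete opening of the bridge are lesser risks.

The fallback sets out from 10 and changes the dienophile. KOtBu in tBuOH–THF (0 °C to rt) should isomerise the propargyl ether to the allenyl ether (Z)-1-(2,4-dimethoxyphenyl)-3-(4-methoxyfuran-2-yl)-2-(propa-1,2-dien-1-yloxy)prop-2-en-1-one F1, which has no [3,3] pathway and whose terminal C=C is a much better dienophile. Gentle warming should give the oxanorbornene cycloadduct (2,4-dimethoxyphenyl)(6-methoxy-7,8-dihydro-4aH-4a,7-epoxyisochromen-3-yl)methanone F2 with the same C4a–C8a and C7–C8 bonds. In the basic medium the bridge should open, pushed by O2 and the C6 methoxy group, and proton shifts should move the exocyclic C8a=C1 double bond into ring A. Acidification then gives 12, where the route is rejoined. Base-mediated isomerisation of propargyl ethers to allenyl ethers followed by intramolecular furan Diels–Alder reaction is known chemistry.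

**Step 2.** The C–O coupling may stall on the electron-rich β-bromofuran or be overtaken by hydrodebromination, and the unmasking may go too far through protonation at furan C5 and hydrolysis of the ring enol ether.

The fallback sets out from 2 and reverses the polarity. Bromine–lithium exchange (nBuLi, THF, −78 °C) and trapping with iPrOBpin should give 2-[5-(dimethoxymethyl)furan-3-yl]-4,4,5,5-tetramethyl-1,3,2-dioxaborolane F3. Chan–Lam etherification with methanol (the divalent copper salt Cu(OAc)2, DMAP, 4 Å molecular sieves, MeOH, air) should give 3, where the route is rejoined; 3 is unmasked to 4 as in step 2.

**Step 4.** The enolate of 8 may undergo a [2,3]-sigmatropic (Wittig-type) shift of its propargyl ether before it meets the aldehyde. Dehydration of 9 may be incomplete, the aldehyde may be lost by Cannizzaro disproportionation, or an E/Z mixture may result.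

The fallback sets out from 8 and 4 and separates addition from elimination. LiN(SiMe3)2 (THF, −78 °C) and then 4 should give 9, isolated. Ac2O, DMAP and Et3N should convert it into 3-(2,4-dimethoxyphenyl)-1-(4-methoxyfuran-2-yl)-3-oxo-2-(prop-2-yn-1-yloxy)propyl acetate F4. DBU (CH2Cl2, rt) should eliminate by E1cB to 10, where the route is rejoined; any E isomer is equilibrated with a trace of iodine.

**Step 3.** Acid-promoted addition to the alkyne, trifluoroacetylation of 5 in place of the desired acyl transfer, or loss of positional selectivity on the arene may lower the efficiency.

The fallback sets out from 6 and forms the ketone by addition of an aryl nucleophile. CDI and MeNHOMe·HCl should give N-methoxy-N-methyl-2-(prop-2-yn-1-yloxy)acetamide F5. A Weinreb ketone synthesis with (2,4-dimethoxyphenyl)magnesium bromide F6 (from 1-bromo-2,4-dimethoxybenzene and Mg, slightly more than two equivalents because the first deprotonates the alkyne; THF, −20 to 0 °C) should give 8, where the route is rejoined.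

## Further compounds

F1 | step 5 | (Z)-1-(2,4-dimethoxyphenyl)-3-(4-methoxyfuran-2-yl)-2-(propa-1,2-dien-1-yloxy)prop-2-en-1-one | C=C=CO/C(=C\c1cc(OC)co1)C(=O)c1ccc(OC)cc1OC
F2 | step 5 | (2,4-dimethoxyphenyl)(6-methoxy-7,8-dihydro-4aH-4a,7-epoxyisochromen-3-yl)methanone (racemic) | COc1ccc(C(=O)C2=CC34OC(CC3=CO2)C(OC)=C4)c(OC)c1
F3 | step 2 | 2-[5-(dimethoxymethyl)furan-3-yl]-4,4,5,5-tetramethyl-1,3,2-dioxaborolane | COC(OC)c1cc(B2OC(C)(C)C(C)(C)O2)co1
F4 | step 4 | 3-(2,4-dimethoxyphenyl)-1-(4-methoxyfuran-2-yl)-3-oxo-2-(prop-2-yn-1-yloxy)propyl acetate (racemic, both diastereomers) | CC(=O)OC(c1cc(OC)co1)C(OCC#C)C(=O)c1ccc(OC)cc1OC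
F5 | step 3 | N-methoxy-N-methyl-2-(prop-2-yn-1-yloxy)acetamide | C#CCOCC(=O)N(C)OC
F6 | step 3 | (2,4-dimethoxyphenyl)magnesium bromide | COc1ccc([Mg]Br)c(OC)c1
A1 | alternative 1 | 6,7-dimethoxyisochroman-4-one | COc1cc2c(cc1OC)C(=O)COC2
A2 | alternative 1 | oxetan-3-one | O=C1COC1
A3 | alternative 1 | 4,5-dimethoxybenzyne (1,2-didehydro-4,5-dimethoxybenzene) | COC1=CC#CC=C1OC
A4 | alternative 1 | 4,5-dimethoxy-2-(trimethylsilyl)phenyl trifluoromethanesulfonate | COc1cc(OS(=O)(=O)C(F)(F)F)c(cc1OC)[Si](C)(C)C
A5 | alternative 1 | 3-(2,4-dimethoxybenzoyl)-6,7-dimethoxyisochroman-4-one (racemic) | COc1ccc(C(=O)C2OCc3cc(OC)c(OC)cc3C2=O)c(OC)c1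
A6 | alternative 2 | (2,4-dimethoxyphenyl)(4,6,7-trimethoxyisochroman-3-yl)methanone (racemic, both diastereomers) | COc1ccc(C(=O)C2OCc3cc(OC)c(OC)cc3C2OC)c(OC)c1
A7 | alternative 2 | 1,5,6-trimethoxy-1,3-dihydroisobenzofuran (racemic) | COC1OCc2cc(OC)c(OC)cc21
A8 | alternative 2 | 2-diazo-1-(2,4-dimethoxyphenyl)ethan-1-one | COc1ccc(C(=O)C=[N+]=[N-])c(OC)c1
A9 | alternative 3 | (2-hydroxy-4-methoxyphenyl)(6,7-dimethoxy-1H-isochromen-3-yl)methanone | COc1ccc(C(=O)C2=Cc3cc(OC)c(OC)cc3CO2)c(O)c1
A10 | alternative 3 | 1-(6,7-dimethoxy-1H-isochromen-3-yl)prop-2-yn-1-one | C#CC(=O)C1=Cc2cc(OC)c(OC)cc2CO1
A11 | alternative 3 | 1,3-dimethoxy-1-(trimethylsilyloxy)buta-1,3-diene (ketene acetal geometry not specified) | C=C(OC)C=C(OC)O[Si](C)(C)C
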